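**Plan**

- Numbering of the target (cyclotetradeca[b]furan): O1, C2(=O), C3(=CH2), C3a, large-ring carbons C4–C15 (Me on C6, C10, C14; OAc on C12), C15a. Enabling feature: the array O1–C15a–C3a–C3(=CH2)–C2 is a homoallylic alcohol whose alkene is the exocyclic methylene, and its C3a–C15a bond is shared by the five- and the fourteen-membered ring. A 2-(alkoxycarbonyl)allyl addition to an enal can therefore make that bond, both rings and both new stereocentres.
- Retrosynthesis: cut O1–C2 and C3a–C15a (acyclic trienal 23 carrying a γ-substituted 2-(methoxycarbonyl)allylboronate); then the =CH2 carbon and C2 off an alkyne C3≡C3a (ynoate 18); then C12–C13 (vinylogous aldol); then C4–C5 (propargyl alkylation), back to geraniol.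
- Forward: geraniol → dienynal 9; a vinylogous Mukaiyama aldol adds C13–C15a and sets C12; ynoate; syn hydroalumination/borylmethylation; the fourteen-membered ring and then the lactone form in the last step, which gives the target itself.
- Stereochemistry: C6=C7 and C10=C11 come from geraniol (C6=C7 through the (E)-selective SeO2 oxidation), C14=C15 from the dienolate addition; C12 from the catalyst-controlled aldol; C3a/C15a from the boronate geometry (anti, hence trans-fused) and the chiral phosphoric acid (aldehyde face).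

Key step: step 16

Assumptions:
- Both (R)-configured catalysts are taken to deliver the carbon nucleophile to the Re face of the aldehyde, the sense usually found for these catalyst classes. The bisphosphoramide of step 8 is the (R,R) Lewis base built from two N,N'-dimethyl-1,1'-binaphthyl-2,2'-diamine phosphoramide units joined by an N,N'-dimethylpentane-1,5-diamine tether. (R)-TRIP is (R)-3,3'-bis(2,4,6-triisopropylphenyl)-1,1'-binaphthyl-2,2'-diyl hydrogen phosphate.
- The ketene acetal geometry of 11 and 12 is not controlled and is of no consequence; it is left open in their SMILES.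

**Route**

Step 1
Reactants: 1 geraniol, (2E)-3,7-dimethylocta-2,6-dien-1-ol
Product: 2 tert-butyl{[(2E)-3,7-dimethylocta-2,6-dien-1-yl]oxy}dimethylsilane
Conditions: TBSCl, imidazole, DMF, 0 °C → rt
Reagents that add atoms: tert-butyldimethylsilyl chloride, CC(C)(C)[Si](C)(C)Cl
Why: Standard silylation of a primary allylic alcohol; the ether should withstand the selenium oxidation, the Appel bromination and the organolithium alkylation that follow.

Step 2
Reactants: 2 tert-butyl{[(2E)-3,7-dimethylocta-2,6-dien-1-yl]oxy}dimethylsilane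
Product: 3 (2E,6E)-8-[(tert-butyldimethylsilyl)oxy]-2,6-dimethylocta-2,6-dien-1-ol
Conditions: SeO2 (cat.), t-BuOOH, salicylic acid (cat.), CH2Cl2, rt
Reagents that add atoms: tert-butyl hydroperoxide, CC(C)(C)OO
Why: Allylic oxidation (ene reaction, then [2,3]-sigmatropic shift of the allylseleninic acid) is selective for the (E)-methyl group of the terminal, more electron-rich trisubstituted alkene, so the new CH2OH should stand trans to the chain.

Step 3
Reactants: 3 (2E,6E)-8-[(tert-butyldimethylsilyl)oxy]-2,6-dimethylocta-2,6-dien-1-ol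
Product: 4 {[(2E,6E)-8-bromo-3,7-dimethylocta-2,6-dien-1-yl]oxy}(tert-butyl)dimethylsilane
Conditions: PPh3, CBr4, CH2Cl2, 0 °C
Reagents that add atoms: carbon tetrabromide, BrC(Br)(Br)Br
Why: Appel bromination of a primary allylic alcohol by SN2 displacement of the alkoxyphosphonium ion should proceed without allylic transposition or loss of alkene geometry.

Step 4
Reactants: 4 {[(2E,6E)-8-bromo-3,7-dimethylocta-2,6-dien-1-yl]oxy}(tert-butyl)dimethylsilane; 5 1-(trimethylsilyl)propyne
Product: 7 tert-butyl{[(2E,6E)-3,7-dimethyl-11-(trimethylsilyl)undeca-2,6-dien-10-yn-1-yl]oxy}dimethylsilane, via 3-(trimethylsilyl)prop-2-yn-1-yllithium 6 (not isolated)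
Conditions: 5, n-BuLi, THF, −78 → −20 °C; then 4, −78 °C → rt
Reagents that add atoms: none
Why: Propargylic lithiation of the silylalkyne and SN2 alkylation of the primary allylic bromide at its CH2 terminus join the three-carbon unit; the silyl group steers the ambident anion to react at the propargylic carbon.

Step 5
Reactants: 7 tert-butyl{[(2E,6E)-3,7-dimethyl-11-(trimethylsilyl)undeca-2,6-dien-10-yn-1-yl]oxy}dimethylsilane
Product: 8 (2E,6E)-3,7-dimethylundeca-2,6-dien-10-yn-1-ol
Conditions: Bu4NF, THF, rt
Reagents that add atoms: none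
Why: Fluoride cleaves the O–Si and the C(sp)–Si bond in one operation, uncovering the allylic alcohol and the terminal alkyne.

Step 6
Reactants: 8 (2E,6E)-3,7-dimethylundeca-2,6-dien-10-yn-1-ol
Product: 9 (2E,6E)-3,7-dimethylundeca-2,6-dien-10-ynal
Conditions: MnO2, CH2Cl2, rt
Reagents that add atoms: none
Why: MnO2 oxidises the allylic alcohol selectively to the enal, leaves the alkyne alone and should keep the (E)-geometry.

Step 7
Reactants: 10 ethyl 3-methylbut-2-enoate
Product: 12 tert-butyl[(1-ethoxy-3-methylbuta-1,3-dien-1-yl)oxy]dimethylsilane, via lithium dienolate 11 (not isolated)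
Conditions: LiN(i-Pr)2 (commercial solution), THF, −78 °C; then TBSCl, −78 °C → rt
Reagents that add atoms: tert-butyldimethylsilyl chloride, CC(C)(C)[Si](C)(C)Cl
Why: Kinetic γ-deprotonation of the senecioate and O-silylation of the extended enolate give the silyl dienol ether needed for the vinylogous Mukaiyama aldol reaction.

Step 8
Reactants: 9 (2E,6E)-3,7-dimethylundeca-2,6-dien-10-ynal; 12 tert-butyl[(1-ethoxy-3-methylbuta-1,3-dien-1-yl)oxy]dimethylsilane
Product: 14 ethyl (2E,5R,6E,10E)-5-hydroxy-3,7,11-trimethylpentadeca-2,6,10-trien-14-ynoate, via trichlorosilyl aldolate 13 (not isolated)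
Conditions: SiCl4, (R,R)-bisphosphoramide (cat.), i-Pr2NEt (cat.), CH2Cl2, −78 °C; aq. NaHCO3
Reagents that add atoms: none
Why: Vinylogous Mukaiyama aldol reaction under Lewis base-activated SiCl4: the phosphoramide-bound trichlorosilyl cation binds the enal, the dienolate attacks through its γ-carbon in an open transition state on the Re face to set the (R)-carbinol centre, and the ester-conjugated alkene should form with (E)-geometry.

Step 9
Reactants: 14 ethyl (2E,5R,6E,10E)-5-hydroxy-3,7,11-trimethylpentadeca-2,6,10-trien-14-ynoate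
Product: 15 (2E,5R,6E,10E)-3,7,11-trimethylpentadeca-2,6,10-trien-14-yne-1,5-diol
Conditions: i-Bu2AlH, CH2Cl2, −78 °C; aq. KNaC4H4O6
Reagents that add atoms: none
Why: i-Bu2AlH reduces the conjugated ester 1,2 to the allylic alcohol at low temperature and should leave the alkenes, the alkyne and the carbinol centre untouched.

Step 10
Reactants: 15 (2E,5R,6E,10E)-3,7,11-trimethylpentadeca-2,6,10-trien-14-yne-1,5-diol
Product: 16 (2E,5R,6E,10E)-3,7,11-trimethyl-1,5-bis[(triethylsilyl)oxy]pentadeca-2,6,10-trien-14-yne
Conditions: Et3SiCl, imidazole, DMF, 0 °C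
Reagents that add atoms: chlorotriethylsilane, CC[Si](Cl)(CC)CC
Why: Both hydroxyl groups are masked as triethylsilyl ethers, which tolerate n-BuLi and the aluminium hydride of the next two steps and can later be removed together under mild acid.

Step 11
Reactants: 16 (2E,5R,6E,10E)-3,7,11-trimethyl-1,5-bis[(triethylsilyl)oxy]pentadeca-2,6,10-trien-14-yne
Product: 18 methyl (6E,10E,12R,14E)-6,10,14-trimethyl-12,16-bis[(triethylsilyl)oxy]hexadeca-6,10,14-trien-2-ynoate, via lithium acetylide 17 (not isolated)
Conditions: n-BuLi, THF, −78 °C; then ClCO2Me, −78 → 0 °C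
Reagents that add atoms: methyl chloroformate, COC(=O)Cl
Why: Deprotonation of the terminal alkyne and C-acylation of the acetylide with a chloroformate is the standard route to a 2-alkynoate.

Step 12
Reactants: 18 methyl (6E,10E,12R,14E)-6,10,14-trimethyl-12,16-bis[(triethylsilyl)oxy]hexadeca-6,10,14-trien-2-ynoate
Product: 20 methyl (2Z,6E,10E,12R,14E)-6,10,14-trimethyl-2-[(4,4,5,5-tetramethyl-1,3,2-dioxaborolan-2-yl)methyl]-12,16-bis[(triethylsilyl)oxy]hexadeca-2,6,10,14-tetraenoate, via alkenylalane 19 (not isolated)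
Conditions: i-Bu2AlH, HMPA, THF, 0 °C; then ICH2Bpin, 0 °C → rt
Reagents that add atoms: 2-(iodomethyl)-4,4,5,5-tetramethyl-1,3,2-dioxaborolane, ICB1OC(C)(C)C(C)(C)O1
Why: The i-Bu2AlH·HMPA complex adds H and Al syn across the ynoate with aluminium on the α-carbon (conjugate hydroalumination), and C-alkylation of this alkenylalane by the iodomethylboronate with retention gives the allylboronate with the chain cis to the ester and trans to CH2B, as known for simple 2-alkynoates.

Step 13
Reactants: 20 methyl (2Z,6E,10E,12R,14E)-6,10,14-trimethyl-2-[(4,4,5,5-tetramethyl-1,3,2-dioxaborolan-2-yl)methyl]-12,16-bis[(triethylsilyl)oxy]hexadeca-2,6,10,14-tetraenoate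
Product: 21 methyl (2Z,6E,10E,12R,14E)-12,16-dihydroxy-6,10,14-trimethyl-2-[(4,4,5,5-tetramethyl-1,3,2-dioxaborolan-2-yl)methyl]hexadeca-2,6,10,14-tetraenoate
Conditions: PPTS (cat.), MeOH, 0 °C
Reagents that add atoms: none
Why: Mild acid-catalysed methanolysis removes both triethylsilyl ethers, while the pinacol boronate, the methyl ester and the alkene geometries should survive.

Step 14
Reactants: 21 methyl (2Z,6E,10E,12R,14E)-12,16-dihydroxy-6,10,14-trimethyl-2-[(4,4,5,5-tetramethyl-1,3,2-dioxaborolan-2-yl)methyl]hexadeca-2,6,10,14-tetraenoate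
Product: 22 methyl (2Z,6E,10E,12R,14E)-12-hydroxy-6,10,14-trimethyl-16-oxo-2-[(4,4,5,5-tetramethyl-1,3,2-dioxaborolan-2-yl)methyl]hexadeca-2,6,10,14-tetraenoate
Conditions: TEMPO (2,2,6,6-tetramethylpiperidin-1-oxyl, cat.), PhI(OAc)2, CH2Cl2, rt
Reagents that add atoms: none
Why: The oxoammonium salt generated from TEMPO and PhI(OAc)2 oxidises the primary allylic alcohol much faster than the hindered secondary one and does not over-oxidise the enal, whose (E)-geometry also prevents lactol formation with the free hydroxyl group.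

Step 15
Reactants: 22 methyl (2Z,6E,10E,12R,14E)-12-hydroxy-6,10,14-trimethyl-16-oxo-2-[(4,4,5,5-tetramethyl-1,3,2-dioxaborolan-2-yl)methyl]hexadeca-2,6,10,14-tetraenoate
Product: 23 methyl (2Z,6E,10E,12R,14E)-12-(acetyloxy)-6,10,14-trimethyl-16-oxo-2-[(4,4,5,5-tetramethyl-1,3,2-dioxaborolan-2-yl)methyl]hexadeca-2,6,10,14-tetraenoate
Conditions: Ac2O, pyridine, DMAP (cat.), CH2Cl2, 0 °C
Reagents that add atoms: acetic anhydride, CC(=O)OC(C)=O
Why: Acylation of the secondary alcohol installs the acetate of the target before ring closure; the uncatalysed addition of the electron-poor allylboronate to the enal should be slow enough at 0 °C for 23 to be handled.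

Step 16
Reactants: 23 methyl (2Z,6E,10E,12R,14E)-12-(acetyloxy)-6,10,14-trimethyl-16-oxo-2-[(4,4,5,5-tetramethyl-1,3,2-dioxaborolan-2-yl)methyl]hexadeca-2,6,10,14-tetraenoate
Product: 25 (3aR,6E,10E,12R,14E,15aS)-6,10,14-trimethyl-3-methylidene-2-oxo-2,3,3a,4,5,8,9,12,13,15a-decahydrocyclotetradeca[b]furan-12-yl acetate (CNP0206931.1), via macrocyclic pinacol borate 24 (not isolated)
Conditions: (R)-TRIP (10 mol%), 4 Å MS, toluene, slow addition of 23 to ca. 1 mM, rt → 40 °C; then PPTS (cat.), rt
Reagents that add atoms: none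
Why: Proposed new method: the phosphoric acid should hydrogen-bond to a boronate oxygen (and through its P=O to the formyl hydrogen), so that the γ-substituted 2-(methoxycarbonyl)allylboronate adds to the enal carbonyl through a closed six-membered chair (Zimmerman–Traxler) transition state with allylic transposition, boron passing from carbon to oxygen, after which the borate oxygen displaces methoxide from the neighbouring ester. The closest known reactions are the chiral phosphoric acid-catalysed allyl- and crotylboration of aldehydes with pinacol boronates and the acid-catalysed intermolecular additions of 2-alkoxycarbonyl allylboronates that give α-methylene-γ-lactones; their intramolecular, macrocycle-forming combination is the untested part. The carbocycle closes as a 14-membered ring in an exo-trig sense at the formyl carbon with the six-membered chair embedded in it, and the lactone then closes 5-exo-trig at the ester carbonyl. The relative configuration of the two new centres is fixed by the boronate geometry from step 12: the tether carbon on the γ-carbon is trans to CH2B and therefore equatorial like the alkenyl residue of the aldehyde, which should give the anti adduct and hence the trans-fused lactone. The absolute sense is set by the catalyst, (R)-TRIP being expected to expose the Re face of the aldehyde, which gives (S) at C15a and (R) at C3a whatever the bias of the remote acetoxy centre. The step needs ring closure to outrun oligomerisation and the catalysed path to outrun the background reaction; the three (E)-trisubstituted alkenes pre-organise the chain, slow addition keeps the concentration low, and the electron-poor boronate is nearly inert towards the enal without acid.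

**Compound list**

1 | geraniol, (2E)-3,7-dimethylocta-2,6-dien-1-ol | CC(C)=CCC/C(C)=C/CO | starting material
2 | tert-butyl{[(2E)-3,7-dimethylocta-2,6-dien-1-yl]oxy}dimethylsilane | CC(C)=CCC/C(C)=C/CO[Si](C)(C)C(C)(C)C | intermediate
3 | (2E,6E)-8-[(tert-butyldimethylsilyl)oxy]-2,6-dimethylocta-2,6-dien-1-ol | OC/C(C)=C/CC/C(C)=C/CO[Si](C)(C)C(C)(C)C | intermediate
4 | {[(2E,6E)-8-bromo-3,7-dimethylocta-2,6-dien-1-yl]oxy}(tert-butyl)dimethylsilane | BrC/C(C)=C/CC/C(C)=C/CO[Si](C)(C)C(C)(C)C | intermediate
5 | 1-(trimethylsilyl)propyne | CC#C[Si](C)(C)C | starting material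
6 | 3-(trimethylsilyl)prop-2-yn-1-yllithium | [Li]CC#C[Si](C)(C)C | intermediate (not isolated)
7 | tert-butyl{[(2E,6E)-3,7-dimethyl-11-(trimethylsilyl)undeca-2,6-dien-10-yn-1-yl]oxy}dimethylsilane | C[Si](C)(C)C#CCC/C(C)=C/CC/C(C)=C/CO[Si](C)(C)C(C)(C)C | intermediate
8 | (2E,6E)-3,7-dimethylundeca-2,6-dien-10-yn-1-ol | C#CCC/C(C)=C/CC/C(C)=C/CO | intermediate
9 | (2E,6E)-3,7-dimethylundeca-2,6-dien-10-ynal | C#CCC/C(C)=C/CC/C(C)=C/C=O | intermediate
10 | ethyl 3-methylbut-2-enoate | CCOC(=O)C=C(C)C | starting material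
11 | lithium 1-ethoxy-3-methylbuta-1,3-dien-1-olate | C=C(C)C=C(OCC)O[Li] | intermediate (not isolated)
12 | tert-butyl[(1-ethoxy-3-methylbuta-1,3-dien-1-yl)oxy]dimethylsilane | C=C(C)C=C(OCC)O[Si](C)(C)C(C)(C)C | intermediate
13 | ethyl (2E,5R,6E,10E)-3,7,11-trimethyl-5-[(trichlorosilyl)oxy]pentadeca-2,6,10-trien-14-ynoate | C#CCC/C(C)=C/CC/C(C)=C/[C@H](O[Si](Cl)(Cl)Cl)C/C(C)=C/C(=O)OCC | intermediate (not isolated)
14 | ethyl (2E,5R,6E,10E)-5-hydroxy-3,7,11-trimethylpentadeca-2,6,10-trien-14-ynoate | C#CCC/C(C)=C/CC/C(C)=C/[C@H](O)C/C(C)=C/C(=O)OCC | intermediate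
15 | (2E,5R,6E,10E)-3,7,11-trimethylpentadeca-2,6,10-trien-14-yne-1,5-diol | C#CCC/C(C)=C/CC/C(C)=C/[C@H](O)C/C(C)=C/CO | intermediate
16 | (2E,5R,6E,10E)-3,7,11-trimethyl-1,5-bis[(triethylsilyl)oxy]pentadeca-2,6,10-trien-14-yne | C#CCC/C(C)=C/CC/C(C)=C/[C@H](O[Si](CC)(CC)CC)C/C(C)=C/CO[Si](CC)(CC)CC | intermediate
17 | lithium acetylide of 16 | [Li]C#CCC/C(C)=C/CC/C(C)=C/[C@H](O[Si](CC)(CC)CC)C/C(C)=C/CO[Si](CC)(CC)CC | intermediate (not isolated)
18 | methyl (6E,10E,12R,14E)-6,10,14-trimethyl-12,16-bis[(triethylsilyl)oxy]hexadeca-6,10,14-trien-2-ynoate | COC(=O)C#CCC/C(C)=C/CC/C(C)=C/[C@H](O[Si](CC)(CC)CC)C/C(C)=C/CO[Si](CC)(CC)CC | intermediate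
19 | methyl (6E,10E,12R,14E)-2-[bis(2-methylpropyl)alumanyl]-6,10,14-trimethyl-12,16-bis[(triethylsilyl)oxy]hexadeca-2,6,10,14-tetraenoate (Al cis to the C3 hydrogen, chain cis to the ester) | COC(=O)/C([Al](CC(C)C)CC(C)C)=C\CC/C(C)=C/CC/C(C)=C/[C@H](O[Si](CC)(CC)CC)C/C(C)=C/CO[Si](CC)(CC)CC | intermediate (not isolated)
20 | methyl (2Z,6E,10E,12R,14E)-6,10,14-trimethyl-2-[(4,4,5,5-tetramethyl-1,3,2-dioxaborolan-2-yl)methyl]-12,16-bis[(triethylsilyl)oxy]hexadeca-2,6,10,14-tetraenoate | COC(=O)/C(CB1OC(C)(C)C(C)(C)O1)=C\CC/C(C)=C/CC/C(C)=C/[C@H](O[Si](CC)(CC)CC)C/C(C)=C/CO[Si](CC)(CC)CC | intermediate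
21 | methyl (2Z,6E,10E,12R,14E)-12,16-dihydroxy-6,10,14-trimethyl-2-[(4,4,5,5-tetramethyl-1,3,2-dioxaborolan-2-yl)methyl]hexadeca-2,6,10,14-tetraenoate | COC(=O)/C(CB1OC(C)(C)C(C)(C)O1)=C\CC/C(C)=C/CC/C(C)=C/[C@H](O)C/C(C)=C/CO | intermediate
22 | methyl (2Z,6E,10E,12R,14E)-12-hydroxy-6,10,14-trimethyl-16-oxo-2-[(4,4,5,5-tetramethyl-1,3,2-dioxaborolan-2-yl)methyl]hexadeca-2,6,10,14-tetraenoate | COC(=O)/C(CB1OC(C)(C)C(C)(C)O1)=C\CC/C(C)=C/CC/C(C)=C/[C@H](O)C/C(C)=C/C=O | intermediate
23 | methyl (2Z,6E,10E,12R,14E)-12-(acetyloxy)-6,10,14-trimethyl-16-oxo-2-[(4,4,5,5-tetramethyl-1,3,2-dioxaborolan-2-yl)methyl]hexadeca-2,6,10,14-tetraenoate | COC(=O)/C(CB1OC(C)(C)C(C)(C)O1)=C\CC/C(C)=C/CC/C(C)=C/[C@H](OC(C)=O)C/C(C)=C/C=O | intermediate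
24 | methyl 2-{(1R,2S,3E,6R,7E,11E)-6-(acetyloxy)-4,8,12-trimethyl-2-[(4,4,5,5-tetramethyl-1,3,2-dioxaborolan-2-yl)oxy]cyclotetradeca-3,7,11-trien-1-yl}prop-2-enoate | C=C(C(=O)OC)[C@H]1CC/C(C)=C/CC/C(C)=C/[C@H](OC(C)=O)C/C(C)=C/[C@@H]1OB1OC(C)(C)C(C)(C)O1 | intermediate (not isolated)
25 | (3aR,6E,10E,12R,14E,15aS)-6,10,14-trimethyl-3-methylidene-2-oxo-2,3,3a,4,5,8,9,12,13,15a-decahydrocyclotetradeca[b]furan-12-yl acetate (CNP0206931.1) | C=C1C(=O)O[C@H]2/C=C(\C)C[C@@H](OC(C)=O)/C=C(\C)CC/C=C(\C)CC[C@H]12 | target

**Count and risks**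

Total step count: 16. Longest linear sequence: 15 steps (steps 1–6 and 8–16, from geraniol); step 7 is the one-step side branch.

Steps most likely to fail:

1. Step 16 (proposed new method). What may go wrong: intermolecular oligomerisation in place of ring closure, a slow catalysed addition that lets the unselective background reaction compete, or poor catalyst control of the aldehyde face against the bias of the remote acetoxy centre.

2. Step 12. What may go wrong: incomplete carbon alkylation of the aluminium intermediate by the iodomethylboronate, or loss of the alkene geometry through the allenoate form of the alane. Fallback, setting out from 18 and coming back at 20: alkenylalane 19 is quenched with I2 to give the (2E)-2-iodo enoate F1 with the same double-bond geometry. A Negishi coupling of F1 with the zinc reagent IZnCH2Bpin under Pd(PPh3)4 catalysis in THF then forms the C–CH2B bond with retention and gives 20. The bond is thus made by cross-coupling at a configurationally fixed alkenyl iodide and not by alkylation of the alane.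

3. Step 14. What may go wrong: competing oxidation of the secondary allylic alcohol, or oxidative loss of the carbon–boron bond. Fallback, setting out from 20 and coming back at 22: Swern oxidation ((COCl)2, DMSO, CH2Cl2, −78 → −30 °C, then Et3N) of bis-silyl ether 20 cleaves and oxidises only the primary allylic triethylsilyl ether and gives the silyloxy enal F2. PPTS/MeOH at 0 °C then frees the secondary alcohol to give 22. The two oxygens are thereby told apart as silyl ethers, so no free diol has to be oxidised selectively.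

**Further compounds**

F1 | step 12 | methyl (2E,6E,10E,12R,14E)-2-iodo-6,10,14-trimethyl-12,16-bis[(triethylsilyl)oxy]hexadeca-2,6,10,14-tetraenoate | COC(=O)/C(I)=C\CC/C(C)=C/CC/C(C)=C/[C@H](O[Si](CC)(CC)CC)C/C(C)=C/CO[Si](CC)(CC)CC
F2 | step 14 | methyl (2Z,6E,10E,12R,14E)-6,10,14-trimethyl-16-oxo-2-[(4,4,5,5-tetramethyl-1,3,2-dioxaborolan-2-yl)methyl]-12-[(triethylsilyl)oxy]hexadeca-2,6,10,14-tetraenoate | COC(=O)/C(CB1OC(C)(C)C(C)(C)O1)=C\CC/C(C)=C/CC/C(C)=C/[C@H](O[Si](CC)(CC)CC)C/C(C)=C/C=O
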